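**Retrosynthetic overview**

1. Numbering of the hydrindane part: C1 = carbinol carbon, C2, C3, C3a, C4 = hydroperoxide carbon, C5, C6 = spiro carbon (also a ring carbon of the trione), C7, C7a.
2. Target ⇐ cobalt/O2 hydroperoxidation of the 4-methylene compound ⇐ gem-diprenylation of the spiro triketone ⇐ dearomative spiro-alkylation (C6–C7) of a 3-substituted acetylphloroglucinol.
3. Key disconnection: C5–C6 and C3a–C4 are made together by a palladium-catalysed conjunctive cross-coupling of an aryl bromide (C6 at the phenol oxidation level), a 2-lithioallyl silyl ether (C4, C5 and the future 4-methyl carbon) and a cyclopentyl boronic ester (C3a–B, trans to the C7 arm).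
4. Enabling feature: C4 is a fully substituted, oxygen-bearing carbon of the six-membered ring, lying between the CH2 C5 on the former aromatic carbon C6 and the stereogenic methine C3a of the five-membered ring. This aryl–CH2–C(X)–C(sp3) array is what a vinylboronate 1,2-shift produces, with boron as a traceless stand-in at C4 and C3a transferred with retention.
5. Ring order: cyclopentane (bought as cyclopentenone; C3a by copper catalysis, C7a and C1 relayed), aromatic ring (bought), then the cyclohexane ring closes as the arene is dearomatised to the trione; C6 and C4 follow by substrate control.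

Key step: step 9

Remark: the enolised 2-acetyl-1,3,5-trione is written in the tautomer of the target SMILES; compound 14 is a mixture of epimers at its boron-bearing carbon, which becomes sp2 in step 12.

**Route**

Step 1
Reactants: 1 2,4,6-trihydroxyacetophenone
Product: 2 3-bromo-2,4,6-trihydroxyacetophenone
Conditions: NBS (1.0 equiv), THF, −78 °C to 0 °C
Reagents that add atoms: N-bromosuccinimide, O=C1CCC(=O)N1Br
Why: Electrophilic aromatic bromination of the very electron-rich phloroglucinol ring; the two free ring positions are equivalent and one equivalent at low temperature should stop at the monobromide.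

Step 2
Reactants: 2 3-bromo-2,4,6-trihydroxyacetophenone
Product: 3 3-bromo-2,4,6-tris(pivaloyloxy)acetophenone
Conditions: PivCl (3.5 equiv), Et3N, DMAP (cat.), CH2Cl2, 0 °C to rt
Reagents that add atoms: pivaloyl chloride, CC(C)(C)C(Cl)=O
Why: DMAP-catalysed O-acylation of the three phenols removes the acidic protons that would quench the boronate of step 9 and gives an electron-poor aryl bromide for oxidative addition.

Step 3
Reactants: 4 cyclopent-2-en-1-one
Product: 5 2-(hydroxymethyl)cyclopent-2-en-1-one
Conditions: aqueous formaldehyde, PBu3 (10 mol %), CHCl3/MeOH, rt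
Reagents that add atoms: formaldehyde, C=O
Why: Morita–Baylis–Hillman reaction: the phosphine adds to the enone, the enolate attacks formaldehyde and elimination returns the enone with the hydroxymethyl group (future C7) on the α-carbon (future C7a).

Step 4
Reactants: 5 2-(hydroxymethyl)cyclopent-2-en-1-one
Product: 6 2-[(tert-butyldimethylsilyloxy)methyl]cyclopent-2-en-1-one
Conditions: TBSCl, imidazole, CH2Cl2, 0 °C to rt
Reagents that add atoms: tert-butyldimethylsilyl chloride, CC(C)(C)[Si](C)(C)Cl
Why: Standard silylation of the primary allylic alcohol; the silyloxy group is too poor a leaving group to be lost from the enolate formed in step 5.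

Step 5
Reactants: 6 2-[(tert-butyldimethylsilyloxy)methyl]cyclopent-2-en-1-one
Product: 7 (2R,3R)-2-[(tert-butyldimethylsilyloxy)methyl]-3-(4,4,5,5-tetramethyl-1,3,2-dioxaborolan-2-yl)cyclopentan-1-one (2,3-trans)
Conditions: B2pin2 (1.1 equiv), CuCl (5 mol %), Josiphos-type ferrocenyl bisphosphine (6 mol %, antipode chosen for 3R), NaOtBu (10 mol %), MeOH (2 equiv), THF, 0 °C to rt; then DBU (10 mol %), CH2Cl2, 0 °C
Reagents that add atoms: bis(pinacolato)diboron, CC1(C)OB(OC1(C)C)B1OC(C)(C)C(C)(C)O1
Why: Copper-catalysed enantioselective conjugate borylation: the ligand-bound copper boryl adds to the β-carbon and sets C3 (future C3a) by catalyst control, methanol protonates the copper enolate, and base equilibration of the α-carbon gives the more stable 2,3-trans ketone (future C7a).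

Step 6
Reactants: 7 (2R,3R)-β-boryl ketone
Product: 8 (1R,2R,3R)-2-[(tert-butyldimethylsilyloxy)methyl]-1-methyl-3-(4,4,5,5-tetramethyl-1,3,2-dioxaborolan-2-yl)cyclopentan-1-ol (OH cis to the CH2OTBS arm, methyl cis to boron)
Conditions: MeMgBr, CeCl3, THF, −78 °C
Reagents that add atoms: methylmagnesium bromide, C[Mg]Br
Why: Organocerium-type 1,2-addition to the cyclopentanone anti to the adjacent C2 side chain (substrate control, as for 2-substituted cyclopentanones) sets the carbinol carbon (future C1); the weakly basic reagent avoids enolisation and leaves the pinacol boronate untouched.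

Step 7
Reactants: 8 (1R,2R,3R)-cyclopentanol boronate
Product: 9 (1R,2R,3R)-triethylsilyl ether of 8
Conditions: TESOTf, 2,6-lutidine, CH2Cl2, −78 °C to 0 °C
Reagents that add atoms: triethylsilyl trifluoromethanesulfonate, CC[Si](CC)(CC)OS(=O)(=O)C(F)(F)F
Why: Silylation of the tertiary alcohol with a silyl triflate removes the last acidic proton before the organolithium step.

Step 8
Reactants: 10 2-bromoprop-2-en-1-ol
Product: 11 (2-bromoallyloxy)(tert-butyl)dimethylsilane
Conditions: TBSCl, imidazole, CH2Cl2, 0 °C to rt
Reagents that add atoms: tert-butyldimethylsilyl chloride, CC(C)(C)[Si](C)(C)Cl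
Why: Standard silylation; the silyl ether survives bromine–lithium exchange at low temperature.

Step 9
Reactants: 11 (2-bromoallyloxy)(tert-butyl)dimethylsilane, 9 cyclopentyl pinacol boronate, 3 3-bromo-2,4,6-tris(pivaloyloxy)acetophenone
Product: 14 tertiary pinacol boronate in which the boron-bearing carbon (future C4) carries CH2OTBS, the CH2–aryl group [aryl = 3-acetyl-2,4,6-tris(pivaloyloxy)phenyl] and the cyclopentane ring carbon (future C3a), via alkenyllithium 12 (not isolated), via lithium boronate complex 13 (not isolated)
Conditions: 11, t-BuLi (2.0 equiv), Et2O, −78 °C; add 9, THF, −78 °C to rt; then 3, Pd(OAc)2 (5 mol %), MandyPhos ferrocenyl bisphosphine (6 mol %), NaOTf, THF, 60 °C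
Reagents that add atoms: none
Why: Bromine–lithium exchange gives alkenyllithium 12, which adds to the boron of 9 to form the tetracoordinate boronate 13; zerovalent palladium (from Pd(OAc)2 and the bisphosphine) inserts into the C–Br bond of 3 and, after bromide abstraction by NaOTf, the cationic arylpalladium binds the alkene of 13 and induces a 1,2-metallate shift of the cyclopentyl carbon from boron to the internal alkene carbon (C3a–C4), after which reductive elimination from the resulting Pd–CH2 alkyl forms the aryl–CH2 bond (C5–C6). The closest known reaction type is the palladium-catalysed conjunctive cross-coupling of α-substituted alkenylboron ate complexes with aryl electrophiles, which gives tertiary boronic esters. No ring is closed in this step; it joins the aromatic fragment, the two-carbon linchpin and the cyclopentane in an open chain. C3a migrates with retention (stereospecific 1,2-shift), so the C3a/C7a trans relationship set in step 5 is carried over, while the new boron-bearing centre forms as an inconsequential mixture that is erased in step 12. The step needs chemoselectivity for the conjunctive pathway over direct Suzuki–Miyaura transfer of the alkenyl group and over β-hydride elimination: the α-substituent slows transmetalation, the wide-bite-angle bisphosphine with a triflate counter-ion favours alkene binding, and the palladium alkyl sits on a CH2 next to a quaternary carbon and has no β-hydrogen.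

Step 10
Reactants: 14 tris-silylated tertiary boronate
Product: 15 triol boronate (two primary alcohols and the tertiary alcohol free; pivalates and boronate intact)
Conditions: HF·pyridine, pyridine, THF, 0 °C to rt
Reagents that add atoms: none
Why: Fluoride cleaves the three silyl ethers under buffered, weakly acidic conditions that should leave the aryl pivalates and the pinacol boronate intact.

Step 11
Reactants: 15 triol boronate
Product: 16 bis(methanesulfonate) of 15 (tertiary alcohol free)
Conditions: MsCl (2.5 equiv), Et3N, CH2Cl2, −20 °C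
Reagents that add atoms: methanesulfonyl chloride, CS(=O)(=O)Cl
Why: Sulfonylation of the two primary alcohols only (the tertiary alcohol does not react): one mesylate becomes the leaving group for ring closure, the other the leaving group β to boron.

Step 12
Reactants: 16 bis(methanesulfonate)
Product: 18 (1R,3aR,6R,7aS)-spiro triketone: 2-acetyl-cyclohexane-1,3,5-trione (enol form) spiro-fused through its C6 to C6 of a trans-hydrindane bearing 1-hydroxy, 1-methyl and 4-methylene, via phloroglucinol mesylate 17 (not isolated)
Conditions: K2CO3 (6 equiv), degassed MeOH (0.01 M), 0 °C to rt; then solvent exchange to DMF, 60 °C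
Reagents that add atoms: none
Why: Carbonate/methanol triggers three known events in sequence: alkoxide attack on boron with elimination of the β-mesylate (boron-Wittig-type β-elimination) to give the 4-methylene group, methanolysis of the pivalates, and 6-exo-tet C-alkylation of the phloroglucinolate at its substituted carbon (dearomative spiro-alkylation; O-alkylation would need an eight-membered ring), which closes the cyclohexane ring trans-fused because both arms are already trans on the cyclopentane; the spiro centre C6 is set by substrate control, the rigid acetyl-chelated C–O flank being expected to take the equatorial site of the chair transition state so that the unsubstituted flank ends axial.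

Step 13
Reactants: 18 spiro triketone
Product: 19 (1R,3aR,6R,7aS)-4,4-diprenyl spiro triketone (target skeleton with 4-methylene in place of C(CH3)(OOH))
Conditions: prenyl bromide (2.5 equiv), NaOMe, MeOH, 0 °C to rt
Reagents that add atoms: 1-bromo-3-methylbut-2-ene, CC(C)=CCBr
Why: Double C-alkylation of the only remaining nucleophilic ring carbon of the β-triketone (the acetyl-bearing carbon is blocked, the spiro carbon is quaternary), as in the gem-diprenylation of acylphloroglucinols; no stereocentre is formed.

Step 14
Reactants: 19 4-methylene diprenyl spiro triketone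
Product: 21 CNP0149131.2, (1R,3aR,4R,6R,7aS) in the numbering above, via triethylsilyl peroxide 20 (not isolated)
Conditions: Co(acac)2 (10 mol %), O2 (1 atm), Et3SiH, ClCH2CH2Cl, rt; then HCl (cat.), MeOH, 0 °C
Reagents that add atoms: dioxygen, O=O
Why: Mukaiyama–Isayama hydroperoxysilylation: cobalt hydride transfers a hydrogen atom to the 1,1-disubstituted alkene (faster than to the trisubstituted prenyl alkenes), the tertiary C4 radical is trapped by O2 on the equatorial face because the axial face is blocked by the syn-axial carbonyl on C6, giving the equatorial peroxide with axial methyl, and acidic methanol removes the silyl group.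

**Compound list**

1 | 2,4,6-trihydroxyacetophenone | CC(=O)c1c(O)cc(O)cc1O | starting material
2 | 3-bromo-2,4,6-trihydroxyacetophenone | CC(=O)c1c(O)cc(O)c(Br)c1O | intermediate
3 | 3-bromo-2,4,6-tris(pivaloyloxy)acetophenone | CC(=O)c1c(OC(=O)C(C)(C)C)cc(OC(=O)C(C)(C)C)c(Br)c1OC(=O)C(C)(C)C | intermediate
4 | cyclopent-2-en-1-one | O=C1C=CCC1 | starting material
5 | 2-(hydroxymethyl)cyclopent-2-en-1-one | OCC1=CCCC1=O | intermediate
6 | 2-[(tert-butyldimethylsilyloxy)methyl]cyclopent-2-en-1-one | CC(C)(C)[Si](C)(C)OCC1=CCCC1=O | intermediate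
7 | (2R,3R)-2-[(tert-butyldimethylsilyloxy)methyl]-3-(pinacolboryl)cyclopentan-1-one | CC(C)(C)[Si](C)(C)OC[C@H]1[C@@H](CCC1=O)B1OC(C)(C)C(C)(C)O1 | intermediate
8 | (1R,2R,3R)-2-[(tert-butyldimethylsilyloxy)methyl]-1-methyl-3-(pinacolboryl)cyclopentan-1-ol | CC(C)(C)[Si](C)(C)OC[C@H]1[C@@H](CC[C@@]1(C)O)B1OC(C)(C)C(C)(C)O1 | intermediate
9 | (1R,2R,3R)-triethylsilyl ether of 8 | CC(C)(C)[Si](C)(C)OC[C@H]1[C@@H](CC[C@@]1(C)O[Si](CC)(CC)CC)B1OC(C)(C)C(C)(C)O1 | intermediate
10 | 2-bromoprop-2-en-1-ol | OCC(Br)=C | starting material
11 | (2-bromoallyloxy)(tert-butyl)dimethylsilane | CC(C)(C)[Si](C)(C)OCC(Br)=C | intermediate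
12 | [3-(tert-butyldimethylsilyloxy)prop-1-en-2-yl]lithium | [Li]C(=C)CO[Si](C)(C)C(C)(C)C | intermediate (not isolated)
13 | lithium boronate from 9 and 12 (cyclopentyl and alkenyl groups on tetracoordinate boron) | CC(C)(C)[Si](C)(C)OC[C@H]1[C@@H](CC[C@@]1(C)O[Si](CC)(CC)CC)[B-]1(OC(C)(C)C(C)(C)O1)C(=C)CO[Si](C)(C)C(C)(C)C.[Li+] | intermediate (not isolated)
14 | tertiary pinacol boronate: boron-bearing carbon with CH2OTBS, CH2–[3-acetyl-2,4,6-tris(pivaloyloxy)phenyl] and the cyclopentyl carbon (ring stereocentres as in 9, retention at the former C–B carbon; epimers at the boron-bearing carbon) | CC(C)(C)[Si](C)(C)OC[C@H]1[C@@H](CC[C@@]1(C)O[Si](CC)(CC)CC)C(CO[Si](C)(C)C(C)(C)C)(Cc1c(OC(=O)C(C)(C)C)cc(OC(=O)C(C)(C)C)c(C(C)=O)c1OC(=O)C(C)(C)C)B1OC(C)(C)C(C)(C)O1 | intermediate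
15 | triol boronate (desilylated 14) | OC[C@H]1[C@@H](CC[C@@]1(C)O)C(CO)(Cc1c(OC(=O)C(C)(C)C)cc(OC(=O)C(C)(C)C)c(C(C)=O)c1OC(=O)C(C)(C)C)B1OC(C)(C)C(C)(C)O1 | intermediate
16 | bis(methanesulfonate) of 15 | CS(=O)(=O)OC[C@H]1[C@@H](CC[C@@]1(C)O)C(COS(C)(=O)=O)(Cc1c(OC(=O)C(C)(C)C)cc(OC(=O)C(C)(C)C)c(C(C)=O)c1OC(=O)C(C)(C)C)B1OC(C)(C)C(C)(C)O1 | intermediate
17 | 3-{2-[(1R,2R,3R)-3-hydroxy-2-(mesyloxymethyl)-3-methylcyclopentyl]allyl}-2,4,6-trihydroxyacetophenone | CS(=O)(=O)OC[C@H]1[C@@H](CC[C@@]1(C)O)C(=C)Cc1c(O)cc(O)c(C(C)=O)c1O | intermediate (not isolated)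
18 | (1R,3aR,6R,7aS)-spiro triketone with 1-hydroxy-1-methyl and 4-methylene on the trans-hydrindane | CC(=O)C1=C(O)CC(=O)[C@]2(C[C@H]3[C@@H](CC[C@@]3(C)O)C(=C)C2)C1=O | intermediate
19 | (1R,3aR,6R,7aS)-gem-diprenyl 4-methylene spiro triketone | CC(=O)C1=C(O)C(CC=C(C)C)(CC=C(C)C)C(=O)[C@]2(C[C@H]3[C@@H](CC[C@@]3(C)O)C(=C)C2)C1=O | intermediate
20 | triethylsilyl peroxide of the target | CC(=O)C1=C(O)C(CC=C(C)C)(CC=C(C)C)C(=O)[C@]2(C[C@H]3[C@@H](CC[C@@]3(C)O)[C@](C)(OO[Si](CC)(CC)CC)C2)C1=O | intermediate (not isolated)
21 | CNP0149131.2 | CC(=O)C1=C(O)C(CC=C(C)C)(CC=C(C)C)C(=O)[C@]2(C[C@H]3[C@@H](CC[C@@]3(C)O)[C@](C)(OO)C2)C1=O | target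

**Totals and risks**

Total step count: 14. Longest linear sequence: 11 steps (steps 3–7 and 9–14, from cyclopent-2-en-1-one).

Steps most likely to fail:

Step 9. The doubly ortho-substituted aryl bromide may enter the catalytic cycle too slowly, so that boronate 13 decays by loss of its allylic silyloxy group or hands its alkenyl group directly to palladium; the 1,2-shift of a hindered secondary carbon onto an α-substituted alkene may also stall. Fallback, stepwise and from known reactions: it sets out from 9. Zweifel olefination with isopropenyllithium (from 2-bromopropene and t-BuLi; then I2, NaOMe) should give the isopropenylcyclopentane F1 with retention at the ring carbon. Ene-type allylic chlorination (Ca(OCl)2, CO2, CH2Cl2/H2O) should give the 2-substituted allyl chloride F2, HF·pyridine the chloro diol F3, and MsCl/Et3N the chloro mesylate F4. C-allylation of unprotected 1 with F4 (K2CO3, MeOH then DMF) should form 17 in the flask, which closes as in step 12; the fallback comes back to the route at 18.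

Step 12. The ring closure may show poor facial selectivity at the spiro carbon (either C–O flank of the planar phloroglucinolate can end axial), and the mesylate may be solvolysed before carbon attack. Fallback, radical instead of anionic formation of the spiro centre with the other ring bond closed last: it sets out from 8 (and 1). Zweifel olefination of 8 (isopropenyllithium, 2 equiv; then I2, NaOMe) should give the isopropenyl alcohol F5, TBAF the diol F6, and TEMPO/PhI(OAc)2 the hydroxy aldehyde F7. Compound 1 with prenyl bromide and NaOMe gives the 4,4-diprenyl acetylphloroglucinol F8. Organocatalytic reductive Knoevenagel alkylation of F8 with F7 (L-proline, Hantzsch ester) should give the C-alkylated triketone F9. Mn(OAc)3·2H2O under O2 in AcOH then oxidises the β-triketone to its carbon radical, which closes 6-endo onto the isopropenyl group; the tertiary radical takes up O2 and the fallback comes back to the route at 21.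

Step 14. Hydrogen-atom transfer to the prenyl alkenes may compete with the 4-methylene group, the β-triketone may sequester cobalt, and the peroxide may be over-reduced to the alcohol. Fallback, peroxide installed before the prenyl groups and carried in protected form: it sets out from 18. Co(acac)2/O2/Et3SiH should give the silyl peroxide F10, acidic methanol the hydroperoxide F11, and 2-methoxypropene with PPTS the 2-methoxyprop-2-yl peroxyketal F12. Prenyl bromide/NaOMe then gives the diprenyl peroxyketal F13, and aqueous acetic acid releases the hydroperoxide; the fallback comes back to the route at 21.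

Further compounds
F1 | step 9 | isopropenylcyclopentane (9 with isopropenyl in place of the boronate, retention) | CC(C)(C)[Si](C)(C)OC[C@H]1[C@@H](CC[C@@]1(C)O[Si](CC)(CC)CC)C(C)=C
F2 | step 9 | 2-substituted allyl chloride from F1 | CC(C)(C)[Si](C)(C)OC[C@H]1[C@@H](CC[C@@]1(C)O[Si](CC)(CC)CC)C(=C)CCl
F3 | step 9 | chloro diol | OC[C@H]1[C@@H](CC[C@@]1(C)O)C(=C)CCl
F4 | step 9 | chloro mesylate | CS(=O)(=O)OC[C@H]1[C@@H](CC[C@@]1(C)O)C(=C)CCl
F5 | step 12 | isopropenyl alcohol (8 with isopropenyl in place of the boronate) | CC(C)(C)[Si](C)(C)OC[C@H]1[C@@H](CC[C@@]1(C)O)C(C)=C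
F6 | step 12 | isopropenyl diol | OC[C@H]1[C@@H](CC[C@@]1(C)O)C(C)=C
F7 | step 12 | hydroxy aldehyde | O=C[C@H]1[C@@H](CC[C@@]1(C)O)C(C)=C
F8 | step 12 | 4,4-diprenyl acetylphloroglucinol (dearomatised) | CC(=O)C1=C(O)C(CC=C(C)C)(CC=C(C)C)C(O)=CC1=O
F9 | step 12 | C-alkylated diprenyl triketone with the isopropenylcyclopentylmethyl arm | CC(=O)C1=C(O)C(CC=C(C)C)(CC=C(C)C)C(O)=C(C[C@H]2[C@@H](CC[C@@]2(C)O)C(C)=C)C1=O
F10 | step 14 | triethylsilyl peroxide of the unprenylated spiro triketone | CC(=O)C1=C(O)CC(=O)[C@]2(C[C@H]3[C@@H](CC[C@@]3(C)O)[C@](C)(OO[Si](CC)(CC)CC)C2)C1=O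
F11 | step 14 | unprenylated hydroperoxide | CC(=O)C1=C(O)CC(=O)[C@]2(C[C@H]3[C@@H](CC[C@@]3(C)O)[C@](C)(OO)C2)C1=O
F12 | step 14 | 2-methoxyprop-2-yl peroxyketal of F11 | CC(=O)C1=C(O)CC(=O)[C@]2(C[C@H]3[C@@H](CC[C@@]3(C)O)[C@](C)(OOC(C)(C)OC)C2)C1=O
F13 | step 14 | diprenyl peroxyketal | CC(=O)C1=C(O)C(CC=C(C)C)(CC=C(C)C)C(=O)[C@]2(C[C@H]3[C@@H](CC[C@@]3(C)O)[C@](C)(OOC(C)(C)OC)C2)C1=O
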